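## Structural features

The target is a flavonol: benzene ring A is fused to the 4-pyranone ring C (a chromen-4-one), and aryl ring B is attached to C2 by a single C–C bond. Ring A carries a free hydroxyl at C5 and methoxy groups at C7 and C8, ring C a hydroxyl at C3, and ring B hydroxyls at C3' and C5' on either side of a methoxy group at C4'. There is no stereocentre, so the problem is purely one of regiochemistry: three ring-A oxygens must be placed and differentiated, and two ring-B phenols must stay free beside a methyl ether. The fragile features are the electron-rich polyoxygenated rings, above all any intermediate with a free para-dihydroxy ring A, which is oxidised by air once deprotonated, and the 3-hydroxy-4-keto unit, which does not tolerate strong oxidants in base. The C5 hydroxyl is hydrogen-bonded to the C4 carbonyl and is the least acidic and least nucleophilic phenol, which is the handle for telling the ring-A oxygens apart. The key step uses the para relationship of O5 and O8: ring A is a para-quinone in its reduced form, and in that quinone C8a is beta to the ring C5 carbonyl and beta to the side-chain C4 carbonyl, so O1–C8a can be formed by conjugate addition instead of the usual condensation.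

## Logic of the disconnections

15 to 14: the two benzyl–oxygen bonds on ring B are cut. The ring-B phenols must be masked through base, alkylation, organolithium and oxidation steps, and benzyl comes off last under neutral reducing conditions that leave the three methyl ethers untouched. The forward step must leave the C2=C3 bond of ring C unreduced.

14 to 11: the C3–O bond is cut. C3–H is the only ring-C position open to directed metalation, so the hydroxyl can be put on after the ring system is complete and 11 is a plain flavone. The forward step must metalate C3 in the presence of the free C5 hydroxyl, which costs one extra equivalent of base, and must keep the lithiated pyranone cold.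

11 to 10: the O8–CH3 bond is cut. This leads back to the 5,8-dihydroxy compound that the key step delivers directly, with no protecting group on ring A. The forward step must alkylate the free C8 hydroxyl and not the chelated C5 hydroxyl, with exclusion of air.

10 to 8, through 9: the O1–C8a bond is cut. Ring C opens to a 1,3-diketone attached to a hydroquinone, so the tricyclic problem becomes two benzene rings joined by a three-carbon chain, and the C8 oxygen comes from a cheap hydroquinone instead of a late C–H oxidation. The forward step must oxidise ring A under neutral conditions before any acid is met, so that the ordinary ring closure through O5 cannot compete.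

8 to 2 and 6: the bond between the central methylene carbon and the ring-B carbonyl carbon is cut. This is the convergent Claisen-type cut, joining a ring-A methyl ketone to a ring-B acyl donor. The forward step must acylate carbon and not either of the two free phenols of 2, which is why the ketone is used as its lithium polyanion 7 and no ester has to be hydrolysed afterwards.

2 to 1: the aryl–acetyl bond is cut. The position para to the methoxy group and ortho to a hydroxyl is the most activated carbon of 1, so the acylation needs no protecting group.

6 to 5 to 3, through 4: the acyl–chlorine bond and the two benzyl–oxygen bonds are cut. This leads to a purchasable acid that already carries the ring-B oxygen pattern with the C4' methyl ether in place. The forward steps must benzylate exhaustively and then free only the carboxyl group.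

## Other disconnections considered

Alternative 1: The cut is O1–C2, with ring C traced back to a five-membered benzofuranone. The aurone (Z)-2-[3,5-bis(benzyloxy)-4-methoxybenzylidene]-4,6,7-trimethoxy-1-benzofuran-3(2H)-one A1 would be brominated to its dibromide A2. In the forward key step (Auwers ring expansion), KOH in ethanol would open the five-membered ring at the bromine-bearing C2, and the released phenoxide would displace the benzylic bromide to give 2-[3,5-bis(benzyloxy)-4-methoxyphenyl]-3-hydroxy-5,7,8-trimethoxychromen-4-one A3.
- In favour: the C3 hydroxyl arrives in the same operation as ring C. On this point the alternative is better than the chosen plan, which needs a separate metalation–borylation–oxidation. It is also a long-established named reaction and passes through no air-sensitive hydroquinone, so it is better on precedent and on handling.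
- Against: bromine would be expected to attack the activated nuclear C–H of ring A between two methoxy groups and the ring-B positions. Dibromides with donor groups para to the benzylic carbon tend to lose HBr back to the aurone level instead of expanding. A3 carries a C5 methyl ether that must be removed peri-selectively beside two benzyl ethers. The ring-A building block for A1 is not an article of commerce.
- Comparison: both plans close ring C through O1, here by substitution at C2, in the chosen plan by conjugate addition at C8a. The step count would be about equal at best (building block, condensation, bromination, expansion, demethylation, hydrogenolysis). The chosen plan delivers the free C5 hydroxyl without a demethylation.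

Alternative 2: The cut is C7–C8, so ring A is built last on a finished pyranone. Methyl (E)-3-[5-(benzyloxy)-6-[3,5-bis(benzyloxy)-4-methoxyphenyl]-2-(methoxymethyl)-4-oxo-4H-pyran-3-yl]-3-methoxyprop-2-enoate A4 would be deprotonated at its methoxymethyl group with LiN(SiMe3)2. The vinylogous enolate would attack the neighbouring ester carbon and, after loss of methoxide and tautomerisation, give 3-(benzyloxy)-2-[3,5-bis(benzyloxy)-4-methoxyphenyl]-7-hydroxy-5,8-dimethoxychromen-4-one A5.
- In favour: the C3 oxygen is already present as a benzyl ether, which is better than the chosen plan on that point. The ring-A oxygen positions are fixed by connectivity and not by aromatic substitution selectivity. No redox chemistry on ring A is needed.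
- Against: A4 is a fully substituted pyranone with four different substituents and would need a long preparation, to construct a benzene ring that can be bought. A5 has the C7 oxygen free and the C5 oxygen methylated, the reverse of the target, so a methylation and a peri-demethylation follow. The base must choose the methoxymethyl C–H over other acidic sites.
- Comparison: mechanistically sound as a Claisen-type benzannulation, but clearly inferior in step economy to a plan in which ring A is purchased with its oxygens in place.

Alternative 3: The cuts are O1–C8a and C4a–C4, then O1–C2. The aryne released by CsF from 3,5-dimethoxy-2-(trimethylsilyl)phenyl trifluoromethanesulfonate A6 would insert into the carboxyl C–O bond of 3-[3,5-bis(benzyloxy)-4-methoxyphenyl]prop-2-ynoic acid A7. The resulting ortho-hydroxyaryl ynone would close to 2-[3,5-bis(benzyloxy)-4-methoxyphenyl]-5,7-dimethoxychromen-4-one A8.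
- In favour: this is the most convergent of the four plans, with ring C assembled from two fragments in one flask. The methoxy group next to the aryne bond directs the carboxylate oxygen to the remote aryne carbon, so the regiochemistry is reliable. Aryne insertion into carboxylic acids is an established reaction type. On convergence and on precedent for the key step it is better than the chosen plan.
- Against: A8 lacks the oxygens at both C8 and C3. It would need peri-demethylation, a persulfate hydroxylation at C8 (an inefficient reaction), 8-O-methylation, C3 hydroxylation and hydrogenolysis. A6 itself takes several steps, and arylpropiolic acids are prone to decarboxylation with fluoride and heat.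
- Comparison: five operations would follow the key step here against three in the chosen plan. The chosen plan carries the C8 oxygen from the first step.

Key step: step 5

Remark on the chemistry: the target has no stereocentre. The lithiated intermediates 7 and 12 are drawn as monomeric covalent lithium species and boronate 13 as its neutral dimethyl ester, although in solution they are aggregates or ate complexes.

Step 1
Reactants: 1 methoxyhydroquinone (2-methoxybenzene-1,4-diol)
Product: 2 1-(2,5-dihydroxy-4-methoxyphenyl)ethanone
Conditions: AcOH, BF3·OEt2, 90 °C; then H2O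
Reagents that add atoms: acetic acid, CC(=O)O
Why: Friedel–Crafts acylation (through the aryl acetate and a Fries-type shift) at the one ring carbon that is para to the methoxy group and ortho to a hydroxyl; the product is held as a difluoroboron chelate of the ortho-hydroxy ketone, which should stop a second acylation.

Step 2
Reactants: 3 3,5-dihydroxy-4-methoxybenzoic acid
Product: 5 3,5-bis(benzyloxy)-4-methoxybenzoic acid, via benzyl ester 4 (not isolated)
Conditions: BnBr (3.3 equiv), K2CO3, DMF, 60 °C; then NaOH, MeOH/H2O, 70 °C; HCl work-up
Reagents that add atoms: benzyl bromide, BrCc1ccccc1; sodium hydroxide, [Na+].[OH-] (oxygen of the restored carboxyl group)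
Why: Williamson etherification of both phenols with concomitant esterification of the carboxylate, followed by saponification, which cleaves only the benzyl ester and leaves the aryl benzyl ethers intact.

Step 3
Reactants: 5 3,5-bis(benzyloxy)-4-methoxybenzoic acid
Product: 6 3,5-bis(benzyloxy)-4-methoxybenzoyl chloride
Conditions: (COCl)2, DMF (cat.), CH2Cl2, 0 °C to rt; evaporate, use crude
Reagents that add atoms: oxalyl chloride, ClC(=O)C(=O)Cl
Why: Acid chloride formation through the Vilsmeier-type chloroiminium catalyst; the by-products are gases and the benzyl and methyl ethers are inert under these mild conditions.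

Step 4
Reactants: 2 1-(2,5-dihydroxy-4-methoxyphenyl)ethanone; 6 3,5-bis(benzyloxy)-4-methoxybenzoyl chloride
Product: 8 1-[3,5-bis(benzyloxy)-4-methoxyphenyl]-3-(2,5-dihydroxy-4-methoxyphenyl)propane-1,3-dione, via trilithio polyanion 7 (not isolated)
Conditions: LiN(SiMe3)2 (4.2 equiv), THF, −78 to −10 °C; then 6 (1.0 equiv), −78 °C to rt; degassed aq. NH4Cl quench under Ar
Reagents that add atoms: LiN(SiMe3)2, [Li]N([Si](C)(C)C)[Si](C)(C)C (lithium of intermediate 7 only)
Why: Crossed Claisen-type C-aroylation of the ketone enolate within the lithium polyanion of a polyhydroxyacetophenone, a known way to ortho-hydroxyaryl 1,3-diketones in which the aggregated lithium phenoxides are acylated more slowly than the enolate carbon; the fourth equivalent of base takes up the more acidic diketone as it forms, and the mildly acidic, air-free quench avoids both cyclodehydration and oxidation.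

Step 5
Reactants: 8 1-[3,5-bis(benzyloxy)-4-methoxyphenyl]-3-(2,5-dihydroxy-4-methoxyphenyl)propane-1,3-dione
Product: 10 2-[3,5-bis(benzyloxy)-4-methoxyphenyl]-5,8-dihydroxy-7-methoxychromen-4-one, via acylquinone 9 (not isolated)
Conditions: Ag2O (1.1 equiv), MgSO4, THF (0.02 M), rt, dark, Ar; filter (Celite); aq. Na2S2O4 wash
Reagents that add atoms: none
Why: Proposed new method: Ag2O should dehydrogenate the hydroquinone of 8 under neutral, anhydrous conditions to the 2-acyl-5-methoxy-1,4-benzoquinone 9, a standard oxidation of acylhydroquinones. In 9 the ring carbon that becomes C8a is the beta carbon of two enones at once (the ring C5 carbonyl and the side-chain C4 carbonyl), whereas C6 is the electron-rich beta carbon of the C7 enol ether, so the tethered nucleophile has one strongly preferred site. The enol oxygen on the ring-B carbon of the enolised diketone should add to C8a, forming O1–C8a and closing ring C in a 6-endo-trig mode, and tautomerisation of the adduct restores an aromatic ring A as the 5,8-dihydroxyflavone 10; no stereocentre is formed. The closest known reaction types are conjugate additions of oxygen, nitrogen and sulfur nucleophiles to C3 of 2-acyl-1,4-benzoquinones and oxidative cyclisations of acylhydroquinones, neither of which has been used to close the pyranone ring of a flavone. The selectivity needed is closure through O1–C8a instead of the ordinary cyclodehydration through the C5 oxygen, which would give the 6-hydroxy-7-methoxy isomer; it is secured because oxidation is complete before any acid is present, after which the C5 oxygen is a quinone carbonyl and can no longer act as a nucleophile. High dilution should suppress intermolecular Michael addition of the diketone carbon to a second quinone, and near-stoichiometric oxidant with a dithionite wash should return any ring A carried on to the quinone level to 10.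

Step 6
Reactants: 10 2-[3,5-bis(benzyloxy)-4-methoxyphenyl]-5,8-dihydroxy-7-methoxychromen-4-one
Product: 11 2-[3,5-bis(benzyloxy)-4-methoxyphenyl]-5-hydroxy-7,8-dimethoxychromen-4-one
Conditions: MeI (1.2 equiv), K2CO3 (1.2 equiv), acetone (degassed), rt to 40 °C, Ar
Reagents that add atoms: iodomethane, CI
Why: Williamson methylation of the free, more acidic C8 phenol; the C5 hydroxyl is locked in a hydrogen bond to the C4 carbonyl and should not be alkylated with a small excess of reagent under mild base, the classical basis of partial methylation of 5-hydroxyflavones.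

Step 7
Reactants: 11 2-[3,5-bis(benzyloxy)-4-methoxyphenyl]-5-hydroxy-7,8-dimethoxychromen-4-one
Product: 14 2-[3,5-bis(benzyloxy)-4-methoxyphenyl]-3,5-dihydroxy-7,8-dimethoxychromen-4-one, via C3-lithiated lithium phenoxide 12 (not isolated), via dimethyl 3-boronate 13 (not isolated)
Conditions: LiN(iPr)2 (3.5 equiv), THF, −78 °C; B(OMe)3, −78 to 0 °C; AcOH, 30% H2O2, 0 °C to rt
Reagents that add atoms: hydrogen peroxide, OO (oxygen at C3); trimethyl borate, COB(OC)OC (boron of intermediate 13 only); LiN(iPr)2, [Li]N(C(C)C)C(C)C (lithium of intermediate 12 only)
Why: Directed C3 lithiation of a flavone, borylation and oxidative C–B to C–O conversion, a known flavone-to-flavonol sequence; the first equivalent of amide turns the C5 hydroxyl into a phenoxide that shields the C4 carbonyl from addition, the second removes the C3 proton, which is activated by the adjacent carbonyl and ring oxygen, and the low temperature should prevent ring opening of the lithiated pyranone.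

Step 8
Reactants: 14 2-[3,5-bis(benzyloxy)-4-methoxyphenyl]-3,5-dihydroxy-7,8-dimethoxychromen-4-one
Product: 15 3,5-dihydroxy-2-(3,5-dihydroxy-4-methoxyphenyl)-7,8-dimethoxychromen-4-one
Conditions: H2 (1 atm), 10% Pd/C, EtOAc/MeOH, rt
Reagents that add atoms: none
Why: Catalytic hydrogenolysis of the two aryl benzyl ethers; the tetrasubstituted, vinylogous-ester C2=C3 bond of a flavonol and the methyl ethers should be untouched at ambient pressure.

## Compound list

1 | methoxyhydroquinone (2-methoxybenzene-1,4-diol) | COc1cc(O)ccc1O | starting material
2 | 1-(2,5-dihydroxy-4-methoxyphenyl)ethanone | COc1cc(O)c(C(C)=O)cc1O | intermediate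
3 | 3,5-dihydroxy-4-methoxybenzoic acid | COc1c(O)cc(C(=O)O)cc1O | starting material
4 | benzyl 3,5-bis(benzyloxy)-4-methoxybenzoate | COc1c(OCc2ccccc2)cc(C(=O)OCc2ccccc2)cc1OCc1ccccc1 | intermediate (not isolated)
5 | 3,5-bis(benzyloxy)-4-methoxybenzoic acid | COc1c(OCc2ccccc2)cc(C(=O)O)cc1OCc1ccccc1 | intermediate
6 | 3,5-bis(benzyloxy)-4-methoxybenzoyl chloride | COc1c(OCc2ccccc2)cc(C(=O)Cl)cc1OCc1ccccc1 | intermediate
7 | trilithio polyanion of 2 (dilithium phenoxide, lithium enolate) | COc1cc(O[Li])c(C(=C)O[Li])cc1O[Li] | intermediate (not isolated)
8 | 1-[3,5-bis(benzyloxy)-4-methoxyphenyl]-3-(2,5-dihydroxy-4-methoxyphenyl)propane-1,3-dione | COc1cc(O)c(C(=O)CC(=O)c2cc(OCc3ccccc3)c(OC)c(OCc3ccccc3)c2)cc1O | intermediate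
9 | 2-{3-[3,5-bis(benzyloxy)-4-methoxyphenyl]-3-oxopropanoyl}-5-methoxycyclohexa-2,5-diene-1,4-dione | COC1=CC(=O)C(C(=O)CC(=O)c2cc(OCc3ccccc3)c(OC)c(OCc3ccccc3)c2)=CC1=O | intermediate (not isolated)
10 | 2-[3,5-bis(benzyloxy)-4-methoxyphenyl]-5,8-dihydroxy-7-methoxychromen-4-one | COc1cc(O)c2c(=O)cc(-c3cc(OCc4ccccc4)c(OC)c(OCc4ccccc4)c3)oc2c1O | intermediate
11 | 2-[3,5-bis(benzyloxy)-4-methoxyphenyl]-5-hydroxy-7,8-dimethoxychromen-4-one | COc1cc(O)c2c(=O)cc(-c3cc(OCc4ccccc4)c(OC)c(OCc4ccccc4)c3)oc2c1OC | intermediate
12 | 3-lithio derivative of 11 as its lithium 5-phenoxide | COc1cc(O[Li])c2c(=O)c([Li])c(-c3cc(OCc4ccccc4)c(OC)c(OCc4ccccc4)c3)oc2c1OC | intermediate (not isolated)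
13 | dimethyl {2-[3,5-bis(benzyloxy)-4-methoxyphenyl]-5-hydroxy-7,8-dimethoxy-4-oxochromen-3-yl}boronate | COB(OC)c1c(-c2cc(OCc3ccccc3)c(OC)c(OCc3ccccc3)c2)oc2c(OC)c(OC)cc(O)c2c1=O | intermediate (not isolated)
14 | 2-[3,5-bis(benzyloxy)-4-methoxyphenyl]-3,5-dihydroxy-7,8-dimethoxychromen-4-one | COc1cc(O)c2c(=O)c(O)c(-c3cc(OCc4ccccc4)c(OC)c(OCc4ccccc4)c3)oc2c1OC | intermediate
15 | 3,5-dihydroxy-2-(3,5-dihydroxy-4-methoxyphenyl)-7,8-dimethoxychromen-4-one | COc1cc(O)c2c(=O)c(O)c(-c3cc(O)c(OC)c(O)c3)oc2c1OC | target

## Step count and least certain steps

Total: 8 steps. Longest linear sequence: 7 steps (steps 2 to 8, from 3); step 1 is a one-step branch that joins at step 4.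

Step 5 (key step, the step bearing the new-method label). The most likely failures are three processes:
- slow ring closure of the hydrogen-bonded enol, so that the reactive acylquinone decomposes;
- intermolecular Michael addition of the diketone carbon of one molecule to the quinone of another;
- over-oxidation of ring A of the cyclised product by redox exchange with quinone that has not yet cyclised.

The fallback uses known chemistry and sets out from 6 together with purchased 1-(2,6-dihydroxy-4-methoxyphenyl)ethanone F1. C-aroylation of the lithium polyanion of F1 with 6 (LiN(SiMe3)2, THF) should give 1-[3,5-bis(benzyloxy)-4-methoxyphenyl]-3-(2,6-dihydroxy-4-methoxyphenyl)propane-1,3-dione F2. Acid-catalysed cyclodehydration (p-TsOH cat., toluene, 80 °C), in which either of the two equivalent hydroxyls closes the ring, should give 2-[3,5-bis(benzyloxy)-4-methoxyphenyl]-5-hydroxy-7-methoxychromen-4-one F3. Elbs persulfate oxidation (K2S2O8, aq. KOH/pyridine, rt) should hydroxylate para to the C5 phenoxide, giving potassium 2-[3,5-bis(benzyloxy)-4-methoxyphenyl]-5-hydroxy-7-methoxy-4-oxochromen-8-yl sulfate F4. This is hydrolysed without isolation (dilute HCl, Na2SO3, 80 °C) to 10, where the route is rejoined. The persulfate step is expected to be inefficient, but it is the classical entry to 5,8-dihydroxyflavones.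

Step 7. The most likely failures are incomplete C3 metalation of the phenoxide-bearing flavone, ring opening of the lithiated pyranone to an ynone phenoxide if the temperature rises, or competing deprotonation at a benzylic C–H. The fallback replaces metalation by electrophilic epoxidation and sets out from 11. Forced benzylation of the chelated phenol (BnBr, K2CO3, DMF, 70 °C) should give 5-(benzyloxy)-2-[3,5-bis(benzyloxy)-4-methoxyphenyl]-7,8-dimethoxychromen-4-one F5; without a free phenol, ring A should tolerate dimethyldioxirane. Epoxidation (dimethyldioxirane, acetone/CH2Cl2, 0 °C to rt) should give the racemic 2,3-epoxide 5-(benzyloxy)-2-[3,5-bis(benzyloxy)-4-methoxyphenyl]-2,3-epoxy-7,8-dimethoxy-2,3-dihydrochromen-4-one F6. Acid-catalysed opening (p-TsOH cat., CH2Cl2) should give 5-(benzyloxy)-2-[3,5-bis(benzyloxy)-4-methoxyphenyl]-3-hydroxy-7,8-dimethoxychromen-4-one F7. Hydrogenolysis of all three benzyl ethers under the conditions of step 8 comes back to the route at 15.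

Step 4. The most likely failures are competing O-aroylation of the unchelated phenoxide, double aroylation, or poor solubility of the polyanion. The fallback is the Baker–Venkataraman sequence and sets out from 2 and 6. Bis-aroylation (6, 2.2 equiv, pyridine, DMAP cat.) should give 2-acetyl-5-methoxy-1,4-phenylene bis[3,5-bis(benzyloxy)-4-methoxybenzoate] F8. Base-induced 1,5-acyl shift of the ester ortho to the acetyl group (KOH, pyridine, 50 °C) should give 5-{3-[3,5-bis(benzyloxy)-4-methoxyphenyl]-3-oxopropanoyl}-4-hydroxy-2-methoxyphenyl 3,5-bis(benzyloxy)-4-methoxybenzoate F9. Saponification of the remaining ester (LiOH, degassed THF/H2O, Ar, then buffered acidification) returns to the route at 8 and gives back acid 5 for reuse.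

Step 6. The most likely failures are air oxidation of the deprotonated para-dihydroxy ring A or partial alkylation of the chelated C5 hydroxyl. The fallback moves the selectivity from the alkylation to a dealkylation and sets out from 10. Exhaustive methylation (MeI in excess, K2CO3, degassed DMF, 60 °C) should give 2-[3,5-bis(benzyloxy)-4-methoxyphenyl]-5,7,8-trimethoxychromen-4-one F10. Chelation-controlled cleavage of the methyl ether peri to the carbonyl (MgBr2·OEt2, toluene/MeCN, 80 °C), which should spare the benzyl ethers that have no neighbouring carbonyl, comes back to the route at 11.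

## Further compounds

F1 | step 5 | 1-(2,6-dihydroxy-4-methoxyphenyl)ethanone (purchased) | COc1cc(O)c(C(C)=O)c(O)c1
F2 | step 5 | 1-[3,5-bis(benzyloxy)-4-methoxyphenyl]-3-(2,6-dihydroxy-4-methoxyphenyl)propane-1,3-dione | COc1cc(O)c(C(=O)CC(=O)c2cc(OCc3ccccc3)c(OC)c(OCc3ccccc3)c2)c(O)c1
F3 | step 5 | 2-[3,5-bis(benzyloxy)-4-methoxyphenyl]-5-hydroxy-7-methoxychromen-4-one | COc1cc(O)c2c(=O)cc(-c3cc(OCc4ccccc4)c(OC)c(OCc4ccccc4)c3)oc2c1
F4 | step 5 | potassium 2-[3,5-bis(benzyloxy)-4-methoxyphenyl]-5-hydroxy-7-methoxy-4-oxochromen-8-yl sulfate | COc1cc(O)c2c(=O)cc(-c3cc(OCc4ccccc4)c(OC)c(OCc4ccccc4)c3)oc2c1OS(=O)(=O)[O-].[K+]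
F5 | step 7 | 5-(benzyloxy)-2-[3,5-bis(benzyloxy)-4-methoxyphenyl]-7,8-dimethoxychromen-4-one | COc1cc(OCc2ccccc2)c2c(=O)cc(-c3cc(OCc4ccccc4)c(OC)c(OCc4ccccc4)c3)oc2c1OC
F6 | step 7 | 5-(benzyloxy)-2-[3,5-bis(benzyloxy)-4-methoxyphenyl]-2,3-epoxy-7,8-dimethoxy-2,3-dihydrochromen-4-one (racemic; one enantiomer of the cis-fused oxirane drawn) | COc1cc(OCc2ccccc2)c2C(=O)[C@H]3O[C@@]3(c3cc(OCc4ccccc4)c(OC)c(OCc4ccccc4)c3)Oc2c1OC
F7 | step 7 | 5-(benzyloxy)-2-[3,5-bis(benzyloxy)-4-methoxyphenyl]-3-hydroxy-7,8-dimethoxychromen-4-one | COc1cc(OCc2ccccc2)c2c(=O)c(O)c(-c3cc(OCc4ccccc4)c(OC)c(OCc4ccccc4)c3)oc2c1OC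
F8 | step 4 | 2-acetyl-5-methoxy-1,4-phenylene bis[3,5-bis(benzyloxy)-4-methoxybenzoate] | COc1cc(OC(=O)c2cc(OCc3ccccc3)c(OC)c(OCc3ccccc3)c2)c(C(C)=O)cc1OC(=O)c1cc(OCc2ccccc2)c(OC)c(OCc2ccccc2)c1
F9 | step 4 | 5-{3-[3,5-bis(benzyloxy)-4-methoxyphenyl]-3-oxopropanoyl}-4-hydroxy-2-methoxyphenyl 3,5-bis(benzyloxy)-4-methoxybenzoate | COc1cc(O)c(C(=O)CC(=O)c2cc(OCc3ccccc3)c(OC)c(OCc3ccccc3)c2)cc1OC(=O)c1cc(OCc2ccccc2)c(OC)c(OCc2ccccc2)c1
F10 | step 6 | 2-[3,5-bis(benzyloxy)-4-methoxyphenyl]-5,7,8-trimethoxychromen-4-one | COc1cc(OC)c2c(=O)cc(-c3cc(OCc4ccccc4)c(OC)c(OCc4ccccc4)c3)oc2c1OC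
A1 | alternative 1 | (Z)-2-[3,5-bis(benzyloxy)-4-methoxybenzylidene]-4,6,7-trimethoxy-1-benzofuran-3(2H)-one | COc1cc(OC)c(OC)c2O/C(=C\c3cc(OCc4ccccc4)c(OC)c(OCc4ccccc4)c3)C(=O)c12
A2 | alternative 1 | 2-bromo-2-{bromo[3,5-bis(benzyloxy)-4-methoxyphenyl]methyl}-4,6,7-trimethoxy-1-benzofuran-3(2H)-one (racemic, mixture of diastereomers; both centres are lost in the ring expansion) | COc1cc(OC)c(OC)c2OC(Br)(C(Br)c3cc(OCc4ccccc4)c(OC)c(OCc4ccccc4)c3)C(=O)c12
A3 | alternative 1 | 2-[3,5-bis(benzyloxy)-4-methoxyphenyl]-3-hydroxy-5,7,8-trimethoxychromen-4-one | COc1cc(OC)c2c(=O)c(O)c(-c3cc(OCc4ccccc4)c(OC)c(OCc4ccccc4)c3)oc2c1OC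
A4 | alternative 2 | methyl (E)-3-[5-(benzyloxy)-6-[3,5-bis(benzyloxy)-4-methoxyphenyl]-2-(methoxymethyl)-4-oxo-4H-pyran-3-yl]-3-methoxyprop-2-enoate | CO/C(=C/C(=O)OC)c1c(COC)oc(-c2cc(OCc3ccccc3)c(OC)c(OCc3ccccc3)c2)c(OCc2ccccc2)c1=O
A5 | alternative 2 | 3-(benzyloxy)-2-[3,5-bis(benzyloxy)-4-methoxyphenyl]-7-hydroxy-5,8-dimethoxychromen-4-one | COc1cc(O)c(OC)c2oc(-c3cc(OCc4ccccc4)c(OC)c(OCc4ccccc4)c3)c(OCc3ccccc3)c(=O)c12
A6 | alternative 3 | 3,5-dimethoxy-2-(trimethylsilyl)phenyl trifluoromethanesulfonate | COc1cc(OC)c([Si](C)(C)C)c(OS(=O)(=O)C(F)(F)F)c1
A7 | alternative 3 | 3-[3,5-bis(benzyloxy)-4-methoxyphenyl]prop-2-ynoic acid | COc1c(OCc2ccccc2)cc(C#CC(=O)O)cc1OCc1ccccc1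
A8 | alternative 3 | 2-[3,5-bis(benzyloxy)-4-methoxyphenyl]-5,7-dimethoxychromen-4-one | COc1cc(OC)c2c(=O)cc(-c3cc(OCc4ccccc4)c(OC)c(OCc4ccccc4)c3)oc2c1
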